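**Plan** (side chain numbered from the benzylic carbon C1' to the terminal methyl C16')
1. Cuts, in retrosynthetic order: both ketones (C5', C12') go back to silylated carbinols; then C1'–C2' and C3'–CH3 (benzylic chloride, Me3Al, terminal alkyne C2'≡C3'); then C4'–C5' (propargylzinc plus enal), C14'=C15' (cross-metathesis) and C12'–C13' (allylzinc plus aldehyde), leaving the C10 chain of geranyl acetate; on the arene, the C–CH2Cl carbon (ortho-formylation).
2. Enabling feature: the E-trisubstituted C2'=C3' alkene, with its methyl on C3' and its C2' joined through the C1' methylene to the benzene ring, is the pattern left by syn-methylmetalation of a 1-alkyne followed by benzylation.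
3. Forward order: no ring is formed, the benzene ring is bought; arene to benzylic chloride in 4 steps; geranyl acetate to the alkyne in 9 steps (C8 hydroxylation, asymmetric hydrogenation, prenyl carbinol on the right, enal on the left, propargyl carbinol, bis-silylation); the halves are joined in the key step; desilylation, double oxidation and phenol release finish.
4. Stereochemistry: C11' (S) from Ru(OAc)2[(S)-BINAP] hydrogenation of the C8-hydroxylated geranyl acetate; C6'=C7' (E) inherited from geranyl acetate; C2'=C3' (E) from syn delivery of methyl and aluminium and a stereoretentive coupling; the C5' and C12' carbinols are epimer mixtures that the oxidation erases.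

Key step: step 14

Assumption: the Ru(OAc)2(BINAP) hydrogenation of the E-2-methylallylic alcohol is taken to attack the same face of the C=C–CH2OH unit as in geraniol, which calls for the (S)-ligand to reach the S centre; the (R)-ligand would be used if the sense proved opposite.

**Fragment A: benzylic chloride**

Step 1
Reactants: 1 4-methoxy-2-methylphenol
Product: 2 2-hydroxy-5-methoxy-3-methylbenzaldehyde
Conditions: MgCl2, Et3N, (CH2O)n, MeCN, reflux
Reagents that add atoms: paraformaldehyde (as formaldehyde), C=O
Why: The magnesium phenoxide directs formaldehyde to the only free ortho position and a second formaldehyde oxidises the benzylic alkoxide in situ (Casnati–Skattebøl ortho-formylation), so a single salicylaldehyde should result.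

Step 2
Reactants: 2 2-hydroxy-5-methoxy-3-methylbenzaldehyde
Product: 3 2-[(tert-butyldimethylsilyl)oxy]-5-methoxy-3-methylbenzaldehyde
Conditions: TBSCl, imidazole, DMF, rt
Reagents that add atoms: tert-butyldimethylsilyl chloride, CC(C)(C)[Si](C)(C)Cl
Why: Imidazole-promoted silylation masks the phenol, which would otherwise quench Me3Al and open an o-quinone methide pathway from the later benzylic chloride.

Step 3
Reactants: 3 2-[(tert-butyldimethylsilyl)oxy]-5-methoxy-3-methylbenzaldehyde
Product: 4 {2-[(tert-butyldimethylsilyl)oxy]-5-methoxy-3-methylphenyl}methanol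
Conditions: NaBH4, MeOH/THF, 0 °C
Reagents that add atoms: none
Why: Borohydride reduction of the aryl aldehyde is fast at 0 °C, and immediate protonation of the benzylic alkoxide in the protic medium should suppress aryl-to-benzyl silyl migration.

Step 4
Reactants: 4 {2-[(tert-butyldimethylsilyl)oxy]-5-methoxy-3-methylphenyl}methanol
Product: 5 tert-butyl[2-(chloromethyl)-4-methoxy-6-methylphenoxy]dimethylsilane
Conditions: PPh3, N-chlorosuccinimide, THF, 0 °C → rt
Reagents that add atoms: N-chlorosuccinimide, O=C1CCC(=O)N1Cl
Why: Appel-type chlorination through the alkoxyphosphonium salt converts the primary benzylic alcohol into the chloride under near-neutral conditions that leave the aryl silyl ether intact.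

**Fragment B: alkyne**

Step 5
Reactants: 6 geranyl acetate
Product: 7 (2E,6E)-8-hydroxy-3,7-dimethylocta-2,6-dien-1-yl acetate
Conditions: SeO2 (cat.), t-BuOOH, salicylic acid (cat.), CH2Cl2, rt
Reagents that add atoms: tert-butyl hydroperoxide, CC(C)(C)OO (terminal oxygen source; SeO2, O=[Se]=O, is the catalytic oxygen carrier)
Why: Riley allylic oxidation in its catalytic form (ene reaction, then [2,3]-sigmatropic shift) hydroxylates the E-methyl of the electron-rich terminal isopropylidene, the alkene next to the acetoxymethyl group being deactivated.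

Step 6
Reactants: 7 (2E,6E)-8-hydroxy-3,7-dimethylocta-2,6-dien-1-yl acetate
Product: 8 (2E,7S)-8-hydroxy-3,7-dimethyloct-2-en-1-yl acetate
Conditions: Ru(OAc)2[(S)-BINAP] (1 mol %), H2 (100 atm), MeOH, 20 °C
Reagents that add atoms: none
Why: Noyori asymmetric hydrogenation: the free hydroxyl binds ruthenium and directs H2 to one face of the allylic alcohol alkene, which sets C7 (the future C11') as S under control of the (S)-BINAP ligand, while the alkene without a free hydroxyl is not reduced.

Step 7
Reactants: 8 (2E,7S)-8-hydroxy-3,7-dimethyloct-2-en-1-yl acetate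
Product: 9 (2E,7S)-3,7-dimethyl-8-oxooct-2-en-1-yl acetate
Conditions: TEMPO (cat.), PhI(OAc)2, CH2Cl2, 0 °C → rt; used crude
Reagents that add atoms: none
Why: TEMPO-catalysed oxidation through the oxoammonium ion stops at the aldehyde and is mild enough that the α-stereocentre should survive if the aldehyde is used at once.

Step 8
Reactants: 9 (2E,7S)-3,7-dimethyl-8-oxooct-2-en-1-yl acetate; 10 allyl bromide
Product: 11 (2E,7S)-8-hydroxy-3,7-dimethylundeca-2,10-dien-1-yl acetate (C8 epimers)
Conditions: Zn dust, THF, 0 °C; aq. NH4Cl work-up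
Reagents that add atoms: allyl bromide (10), C=CCBr
Why: Barbier allylation: allylzinc bromide formed in the flask adds to the aldehyde through a six-membered transition state faster than it attacks the acetate and without enolising the α-methyl aldehyde, and the new carbinol centre is later erased by oxidation.

Step 9
Reactants: 11 (2E,7S)-8-hydroxy-3,7-dimethylundeca-2,10-dien-1-yl acetate; 12 2-methylbut-2-ene
Product: 13 (2E,7S)-8-hydroxy-3,7,11-trimethyldodeca-2,10-dien-1-yl acetate (C8 epimers)
Conditions: second-generation Grubbs catalyst (H2IMes)(PCy3)Cl2Ru=CHPh (5 mol %), excess 12, CH2Cl2, 40 °C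
Reagents that add atoms: 2-methylbut-2-ene (12), CC=C(C)C
Why: Olefin cross-metathesis of the terminal alkene with excess 2-methylbut-2-ene transfers an isopropylidene unit and releases propene, the standard way to turn an allyl into a prenyl group, while the hindered trisubstituted alkene does not engage the ruthenium carbene.

Step 10
Reactants: 13 (2E,7S)-8-hydroxy-3,7,11-trimethyldodeca-2,10-dien-1-yl acetate
Product: 14 (2E,7S)-3,7,11-trimethyldodeca-2,10-diene-1,8-diol (C8 epimers)
Conditions: K2CO3 (0.2 equiv), MeOH, 0 °C → rt
Reagents that add atoms: none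
Why: Base-catalysed transesterification removes the acetate without touching either alkene or the stereocentre, which has no acidic α-hydrogen at this stage.

Step 11
Reactants: 14 (2E,7S)-3,7,11-trimethyldodeca-2,10-diene-1,8-diol
Product: 15 (2E,7S)-8-hydroxy-3,7,11-trimethyldodeca-2,10-dienal (C8 epimers)
Conditions: MnO2, CH2Cl2, rt
Reagents that add atoms: none
Why: MnO2 oxidises only the allylic primary alcohol, leaves the non-allylic secondary carbinol alone and should give the E-enal without geometric isomerisation.

Step 12
Reactants: 15 (2E,7S)-8-hydroxy-3,7,11-trimethyldodeca-2,10-dienal; 16 propargyl bromide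
Product: 17 (5E,10S)-6,10,14-trimethylpentadeca-5,13-dien-1-yne-4,11-diol (C4 and C11 epimers)
Conditions: Zn dust, THF, 0 °C → rt; aq. NH4Cl work-up
Reagents that add atoms: propargyl bromide (16), C#CCBr
Why: Zinc-mediated Barbier propargylation: the allenylzinc bromide formed in the flask adds 1,2 to the enal with SE2' transposition to give the homopropargylic alcohol, and the new carbinol centre is again a mixture that oxidation removes.

Step 13
Reactants: 17 (5E,10S)-6,10,14-trimethylpentadeca-5,13-dien-1-yne-4,11-diol
Product: 18 (5E,10S)-6,10,14-trimethyl-4,11-bis(triethylsilyloxy)pentadeca-5,13-dien-1-yne (C4 and C11 epimers)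
Conditions: TESCl, imidazole, DMAP (cat.), DMF, 0 °C → rt
Reagents that add atoms: chlorotriethylsilane, CC[Si](Cl)(CC)CC
Why: Silylation of both secondary alcohols removes the acidic protons and masks the future ketones as groups that tolerate Me3Al yet are cleaved by mild acid in the presence of the aryl tert-butyldimethylsilyl ether.

**Union and endgame**

Step 14
Reactants: 18 (5E,10S)-6,10,14-trimethyl-4,11-bis(triethylsilyloxy)pentadeca-5,13-dien-1-yne; 19 trimethylaluminium; 5 tert-butyl[2-(chloromethyl)-4-methoxy-6-methylphenoxy]dimethylsilane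
Product: 21 tert-butyl{2-[(2E,6E,11S)-3,7,11,15-tetramethyl-5,12-bis(triethylsilyloxy)hexadeca-2,6,14-trien-1-yl]-4-methoxy-6-methylphenoxy}dimethylsilane (C5 and C12 epimers), via alkenyldimethylalane 20 (not isolated)
Conditions: 19 (3 equiv), Cp2ZrCl2 (0.2 equiv), H2O (1 equiv), CH2Cl2, −20 → 0 °C; volatiles removed, THF; then 5, NiCl2(PPh3)2 (5 mol %) pre-reduced with n-BuLi (10 mol %), 0 °C → rt
Reagents that add atoms: trimethylaluminium (19), C[Al](C)C
Why: Cp2ZrCl2 and Me3Al form a methylzirconium–aluminium species that adds methyl and metal syn across the terminal C2'≡C3' bond with methyl on the internal carbon C3', and metal exchange gives the (E)-2-methylalkenylalane 20 (Negishi zirconium-catalysed carboalumination). Zerovalent nickel, made from NiCl2(PPh3)2 and n-BuLi, then inserts into the benzylic C–Cl bond of 5, the alkenyl group passes from aluminium to nickel with retention and reductive elimination forms C1'–C2'; the closest known reaction type is the one-pot methylalumination and nickel-catalysed benzylation of terminal alkynes with benzylic chlorides. No ring is closed and no stereocentre is created, so the only stereochemical issue is alkene geometry: cis delivery of methyl and aluminium places C4' trans to the metal, and the retentive coupling carries this over as the E-configured C2'=C3' bond. The step needs metalation at the terminal carbon, which the steric and electronic bias of a monosubstituted alkyne secures, and chemoselectivity over the two trisubstituted alkenes, which are inert to Me3Al/Cp2ZrCl2 at or below room temperature. It also needs the oxygen functions to survive, which is why both future ketones are silylated carbinols and the phenol a silyl ether, and why the water-accelerated low-temperature variant is chosen to shorten the exposure of the allylic C5' silyl ether to the Lewis-acidic medium. Transfer of the alkenyl group in preference to methyl from the mixed alane is the normal course for sp2 ligands on aluminium.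

Step 15
Reactants: 21 tert-butyl{2-[(2E,6E,11S)-3,7,11,15-tetramethyl-5,12-bis(triethylsilyloxy)hexadeca-2,6,14-trien-1-yl]-4-methoxy-6-methylphenoxy}dimethylsilane
Product: 22 (2E,6E,11S)-1-{2-[(tert-butyldimethylsilyl)oxy]-5-methoxy-3-methylphenyl}-3,7,11,15-tetramethylhexadeca-2,6,14-triene-5,12-diol (C5 and C12 epimers)
Conditions: PPTS (cat.), MeOH/CH2Cl2, 0 °C
Reagents that add atoms: none
Why: Acid-catalysed methanolysis cleaves the two alkyl triethylsilyl ethers far faster than the hindered aryl tert-butyldimethylsilyl ether, and the weak acid at 0 °C should not ionise the allylic C5' carbinol.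

Step 16
Reactants: 22 (2E,6E,11S)-1-{2-[(tert-butyldimethylsilyl)oxy]-5-methoxy-3-methylphenyl}-3,7,11,15-tetramethylhexadeca-2,6,14-triene-5,12-diol
Product: 23 (2E,6E,11S)-1-{2-[(tert-butyldimethylsilyl)oxy]-5-methoxy-3-methylphenyl}-3,7,11,15-tetramethylhexadeca-2,6,14-triene-5,12-dione
Conditions: Dess–Martin periodinane (3 equiv), NaHCO3, CH2Cl2, 0 °C
Reagents that add atoms: none
Why: Bicarbonate-buffered Dess–Martin oxidation converts both secondary carbinols into ketones under non-enolising conditions, which should keep the C2'=C3' and C14'=C15' alkenes out of conjugation and leave C11' untouched, while the silylated phenol is shielded from oxidation to a quinone.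

Step 17
Reactants: 23 (2E,6E,11S)-1-{2-[(tert-butyldimethylsilyl)oxy]-5-methoxy-3-methylphenyl}-3,7,11,15-tetramethylhexadeca-2,6,14-triene-5,12-dione
Product: 24 (2E,6E,11S)-1-(2-hydroxy-5-methoxy-3-methylphenyl)-3,7,11,15-tetramethylhexadeca-2,6,14-triene-5,12-dione (CNP0301021.1)
Conditions: TBAF, AcOH (1:1), THF, 0 °C
Reagents that add atoms: none
Why: Fluoride attacks silicon of the aryl silyl ether, whose phenoxide is a good leaving group, and the acetic acid buffer protonates the phenoxide at once so that neither the skipped enone system nor the α-stereocentre C11' should be exposed to base.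

**Compound list**
1 | 4-methoxy-2-methylphenol | COc1ccc(O)c(C)c1 | starting material
2 | 2-hydroxy-5-methoxy-3-methylbenzaldehyde | COc1cc(C)c(O)c(C=O)c1 | intermediate
3 | 2-[(tert-butyldimethylsilyl)oxy]-5-methoxy-3-methylbenzaldehyde | COc1cc(C)c(O[Si](C)(C)C(C)(C)C)c(C=O)c1 | intermediate
4 | {2-[(tert-butyldimethylsilyl)oxy]-5-methoxy-3-methylphenyl}methanol | COc1cc(C)c(O[Si](C)(C)C(C)(C)C)c(CO)c1 | intermediate
5 | tert-butyl[2-(chloromethyl)-4-methoxy-6-methylphenoxy]dimethylsilane | COc1cc(C)c(O[Si](C)(C)C(C)(C)C)c(CCl)c1 | intermediate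
6 | geranyl acetate, (2E)-3,7-dimethylocta-2,6-dien-1-yl acetate | CC(C)=CCC/C(C)=C/COC(C)=O | starting material
7 | (2E,6E)-8-hydroxy-3,7-dimethylocta-2,6-dien-1-yl acetate | CC(=O)OC/C=C(\C)CC/C=C(\C)CO | intermediate
8 | (2E,7S)-8-hydroxy-3,7-dimethyloct-2-en-1-yl acetate | CC(=O)OC/C=C(\C)CCC[C@H](C)CO | intermediate
9 | (2E,7S)-3,7-dimethyl-8-oxooct-2-en-1-yl acetate | CC(=O)OC/C=C(\C)CCC[C@H](C)C=O | intermediate
10 | allyl bromide | C=CCBr | starting material
11 | (2E,7S)-8-hydroxy-3,7-dimethylundeca-2,10-dien-1-yl acetate, C8 epimers | CC(=O)OC/C=C(\C)CCC[C@H](C)C(O)CC=C | intermediate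
12 | 2-methylbut-2-ene | CC=C(C)C | starting material
13 | (2E,7S)-8-hydroxy-3,7,11-trimethyldodeca-2,10-dien-1-yl acetate, C8 epimers | CC(=O)OC/C=C(\C)CCC[C@H](C)C(O)CC=C(C)C | intermediate
14 | (2E,7S)-3,7,11-trimethyldodeca-2,10-diene-1,8-diol, C8 epimers | OC/C=C(\C)CCC[C@H](C)C(O)CC=C(C)C | intermediate
15 | (2E,7S)-8-hydroxy-3,7,11-trimethyldodeca-2,10-dienal, C8 epimers | O=C/C=C(\C)CCC[C@H](C)C(O)CC=C(C)C | intermediate
16 | propargyl bromide | C#CCBr | starting material
17 | (5E,10S)-6,10,14-trimethylpentadeca-5,13-dien-1-yne-4,11-diol, C4 and C11 epimers | C#CCC(O)/C=C(\C)CCC[C@H](C)C(O)CC=C(C)C | intermediate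
18 | (5E,10S)-6,10,14-trimethyl-4,11-bis(triethylsilyloxy)pentadeca-5,13-dien-1-yne, C4 and C11 epimers | C#CCC(O[Si](CC)(CC)CC)/C=C(\C)CCC[C@H](C)C(O[Si](CC)(CC)CC)CC=C(C)C | intermediate
19 | trimethylaluminium | C[Al](C)C | starting material
20 | dimethyl[(1E,5E,10S)-2,6,10,14-tetramethyl-4,11-bis(triethylsilyloxy)pentadeca-1,5,13-trien-1-yl]alumane | C[Al](C)/C=C(\C)CC(O[Si](CC)(CC)CC)/C=C(\C)CCC[C@H](C)C(O[Si](CC)(CC)CC)CC=C(C)C | intermediate
21 | tert-butyl{2-[(2E,6E,11S)-3,7,11,15-tetramethyl-5,12-bis(triethylsilyloxy)hexadeca-2,6,14-trien-1-yl]-4-methoxy-6-methylphenoxy}dimethylsilane, C5 and C12 epimers | COc1cc(C)c(O[Si](C)(C)C(C)(C)C)c(C/C=C(\C)CC(O[Si](CC)(CC)CC)/C=C(\C)CCC[C@H](C)C(O[Si](CC)(CC)CC)CC=C(C)C)c1 | intermediate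
22 | (2E,6E,11S)-1-{2-[(tert-butyldimethylsilyl)oxy]-5-methoxy-3-methylphenyl}-3,7,11,15-tetramethylhexadeca-2,6,14-triene-5,12-diol, C5 and C12 epimers | COc1cc(C)c(O[Si](C)(C)C(C)(C)C)c(C/C=C(\C)CC(O)/C=C(\C)CCC[C@H](C)C(O)CC=C(C)C)c1 | intermediate
23 | (2E,6E,11S)-1-{2-[(tert-butyldimethylsilyl)oxy]-5-methoxy-3-methylphenyl}-3,7,11,15-tetramethylhexadeca-2,6,14-triene-5,12-dione | COc1cc(C)c(O[Si](C)(C)C(C)(C)C)c(C/C=C(\C)CC(=O)/C=C(\C)CCC[C@H](C)C(=O)CC=C(C)C)c1 | intermediate
24 | (2E,6E,11S)-1-(2-hydroxy-5-methoxy-3-methylphenyl)-3,7,11,15-tetramethylhexadeca-2,6,14-triene-5,12-dione | COc1cc(C)c(O)c(C/C=C(\C)CC(=O)/C=C(\C)CCC[C@H](C)C(=O)CC=C(C)C)c1 | target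

**Totals**
Total step count: 17. Longest linear sequence: 13 steps (steps 5 to 17, from geranyl acetate 6 to 24).

**Steps most likely to fail**

Step 14. The nickel stage may be outrun by reductive homocoupling of the benzylic chloride or by methyl transfer from aluminium, and long contact with the Lewis-acidic alane may erode the allylic C5' silyl ether. The fallback sets out from 18 and 5 and comes back at 21, and it reverses the polarity of the coupling partners. The alane 20 is formed as in step 14 but quenched at −30 °C with I2 in THF to give (1E,5E,10S)-1-iodo-2,6,10,14-tetramethyl-4,11-bis(triethylsilyloxy)pentadeca-1,5,13-triene F1. Chloride 5 is converted with Zn dust and LiCl in THF into {2-[(tert-butyldimethylsilyl)oxy]-5-methoxy-3-methylbenzyl}zinc chloride F2. Negishi coupling of the two with Pd(PPh3)4 in THF at room temperature should give 21 with the alkene geometry retained, the aluminium reagent being gone before the C–C bond is made.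

Step 6. The catalyst may discriminate the alkene faces poorly for a 2-methyl-substituted allylic alcohol, may show the opposite sense to the one assumed, or may turn over slowly. The fallback sets out from 7 and comes back at 8. It moves the reduction to the carboxylic acid oxidation level, where 2-methylalk-2-enoic acids of the tiglic acid class are among the best substrates for BINAP–ruthenium dicarboxylates and the (S)-ligand is known to give the (S)-acid. Alcohol 7 is oxidised with MnO2 to (2E,6E)-3,7-dimethyl-8-oxoocta-2,6-dien-1-yl acetate F3. Pinnick oxidation (NaClO2, NaH2PO4, 2-methylbut-2-ene, t-BuOH/H2O) converts it into (2E,6E)-8-acetoxy-2,6-dimethylocta-2,6-dienoic acid F4. Hydrogenation with Ru(OAc)2[(S)-H8-BINAP] in MeOH should give (2S,6E)-8-acetoxy-2,6-dimethyloct-6-enoic acid F5. Activation with isobutyl chloroformate and N-methylmorpholine in THF at −15 °C gives the (2S,6E)-8-acetoxy-2,6-dimethyloct-6-enoic isobutyl carbonic anhydride F6, which is not isolated and is reduced with NaBH4 in THF/H2O to 8 without touching the acetate or the alkene.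

Step 17. Fluoride or the liberated phenoxide may act as a base, moving the C2'=C3' alkene into conjugation with the C5' ketone or epimerising C11'. The fallback sets out from 22 and comes back at 24. It removes the silyl group before the ketones exist and replaces it by an acyl group that comes off at neutral pH. Diol 22 is treated with TBAF in THF to give 2-[(2E,6E,11S)-5,12-dihydroxy-3,7,11,15-tetramethylhexadeca-2,6,14-trien-1-yl]-4-methoxy-6-methylphenol F7. The phenoxide alone is acetylated (Ac2O, K2CO3, acetone, 0 °C) to 2-[(2E,6E,11S)-5,12-dihydroxy-3,7,11,15-tetramethylhexadeca-2,6,14-trien-1-yl]-4-methoxy-6-methylphenyl acetate F8. Dess–Martin oxidation as in step 16 gives 2-[(2E,6E,11S)-3,7,11,15-tetramethyl-5,12-dioxohexadeca-2,6,14-trien-1-yl]-4-methoxy-6-methylphenyl acetate F9. The aryl acetate is then cleaved with NH4OAc in aqueous MeOH at room temperature to give 24.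

**Further compounds**
F1 | step 14 | (1E,5E,10S)-1-iodo-2,6,10,14-tetramethyl-4,11-bis(triethylsilyloxy)pentadeca-1,5,13-triene | I/C=C(\C)CC(O[Si](CC)(CC)CC)/C=C(\C)CCC[C@H](C)C(O[Si](CC)(CC)CC)CC=C(C)C
F2 | step 14 | {2-[(tert-butyldimethylsilyl)oxy]-5-methoxy-3-methylbenzyl}zinc chloride | COc1cc(C)c(O[Si](C)(C)C(C)(C)C)c(C[Zn]Cl)c1
F3 | step 6 | (2E,6E)-3,7-dimethyl-8-oxoocta-2,6-dien-1-yl acetate | CC(=O)OC/C=C(\C)CC/C=C(\C)C=O
F4 | step 6 | (2E,6E)-8-acetoxy-2,6-dimethylocta-2,6-dienoic acid | CC(=O)OC/C=C(\C)CC/C=C(\C)C(=O)O
F5 | step 6 | (2S,6E)-8-acetoxy-2,6-dimethyloct-6-enoic acid | CC(=O)OC/C=C(\C)CCC[C@H](C)C(=O)O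
F6 | step 6 | (2S,6E)-8-acetoxy-2,6-dimethyloct-6-enoic isobutyl carbonic anhydride | CC(=O)OC/C=C(\C)CCC[C@H](C)C(=O)OC(=O)OCC(C)C
F7 | step 17 | 2-[(2E,6E,11S)-5,12-dihydroxy-3,7,11,15-tetramethylhexadeca-2,6,14-trien-1-yl]-4-methoxy-6-methylphenol | COc1cc(C)c(O)c(C/C=C(\C)CC(O)/C=C(\C)CCC[C@H](C)C(O)CC=C(C)C)c1
F8 | step 17 | 2-[(2E,6E,11S)-5,12-dihydroxy-3,7,11,15-tetramethylhexadeca-2,6,14-trien-1-yl]-4-methoxy-6-methylphenyl acetate | COc1cc(C)c(OC(C)=O)c(C/C=C(\C)CC(O)/C=C(\C)CCC[C@H](C)C(O)CC=C(C)C)c1
F9 | step 17 | 2-[(2E,6E,11S)-3,7,11,15-tetramethyl-5,12-dioxohexadeca-2,6,14-trien-1-yl]-4-methoxy-6-methylphenyl acetate | COc1cc(C)c(OC(C)=O)c(C/C=C(\C)CC(=O)/C=C(\C)CCC[C@H](C)C(=O)CC=C(C)C)c1
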